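The nucleophile binds the acid set free far more tightly than the free base does, 2400 M⁻¹ against 15 M⁻¹, so I asked whether the free base could matter at all.

all flasks: electrophile 0.20 M; nucleophile 0.220 M; scavenger 0.100 M; time 1.5 h
- Monday's: free base 0.160 M
- Tuesday's: free base 0.320 M

    nucleophile + acid set free ⇌ protonated nucleophile, settled at all times (K1 = 2400 M⁻¹)
    acid set free + free base ⇌ salt of the base, settled at all times (K2 = 15 M⁻¹)
    electrophile + nucleophile → acid set free + target (k3 = 0.24 M⁻¹ min⁻¹)
    acid set free + scavenger → scavenged by-product (k4 = 3.6 M⁻¹ min⁻¹)
    nucleophile + target → over-reaction product (k5 = 0.080 M⁻¹ min⁻¹)
    nucleophile + acid set free ⇌ idle adduct, settled at all times (K6 = 960 M⁻¹)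

- part of the electrophile that has reacted at the end, Monday's
- part of the electrophile that has reacted at the end, Tuesday's
- what raising the concentration of free base from its lowest to its highest value here does to the part of the electrophile that has reacted (changes below 5 percentage points count as none) (no change / it falls / it rises)

- amounts and yields of acid set free count idle adduct too
- run time (Monday's): 1.5 h

I reckoned in powers of ten and took the settings in turn.

1. Free base. Monday's flask started at 2.49. This is the tilt: the powers of ten by which the nucleophile's hold on acid, its constants for protonated nucleophile and idle adduct summed and multiplied by [nucleophile], exceeds the free base's constant multiplied by [free base]. Doubling [free base] took off 0.301, leaving Tuesday's flask at 2.19 at the start, still more than one power of ten. I expected no change.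

2. Nucleophile. Each electrophile reacted spends one nucleophile, and its acid ties up another. The nucleophile is therefore the limiting reagent at two per electrophile, and I expected a stop at 55.0% of the electrophile, moving in step with [nucleophile] at fixed [electrophile]. The electrophile's half-life by the target-making step alone, at the charged concentrations, was 0.22 h, shorter than the run of 1.5 h, so I expected Monday's flask to reach that stop.

3. Electrophile. At fixed [nucleophile], the same stop, spread over a larger charge, is a smaller percentage.

4. Scavenger and time. Each acid scavenged returns one nucleophile, so I expected the flasks to pass the stop, by an amount I did not reckon.

I committed to 55.0% for both flasks. The forecast gave 59% and 60%, no change, holding that the “nucleophile binds acid far more strongly than the weak free base does”.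

Monday's flask reached 57.6% and Tuesday's 58.1%, a change of 0.52 percentage points, below the margin of 5 points: no change. Turned one at a time on Tuesday's flask, the settings moved its answer at most by: nucleophile (12 points), then electrophile (10 points), then time (2.9 points), then scavenger (0.71 points), then free base (0.29 points). At the end, the tilt, read now as acid held in protonated nucleophile and idle adduct over acid held in salt of the base, stood at 1.22 in Monday's flask and 0.926 in Tuesday's, which by then was under one power of ten.

A neighbour of Monday's flask held a quarter of the nucleophile, 0.055 M. Its tilt at the start came to 1.89, more than one power of ten, so the same reckoning put its stop at 13.7%. That neighbour reached 19.1%, more than the stop, with target at 18.5%. Its scavenged by-product stood at 0.0232 M, and 81% of its electrophile was left at the end.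

The constants are assumed; what happens was integrated by code.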